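## Analysis of the target

The target 17 is methyl (1R,2S,3S)-7-hydroxy-1-(4-hydroxy-3-methoxyphenyl)-3-(hydroxymethyl)-6-methoxy-1,2,3,4-tetrahydronaphthalene-2-carboxylate, an aryltetralin cyclolignan. The aromatic ring A (C4a to C8a, methoxyl on C6, hydroxyl on C7) is fused to the saturated ring B (C1 to C4), and C1 carries a pendant 4-hydroxy-3-methoxyphenyl ring (ring C). The same locants are used for every bicyclic intermediate below.

The three stereocentres C1, C2 and C3 are contiguous and all-trans: aryl group, ester and hydroxymethyl group lie on alternating faces, so all three can be equatorial on the half-chair. This is the thermodynamically preferred arrangement. C2 is α to the ester and can be equilibrated by base, and C3 can be equilibrated only while it still carries a carbonyl group. C1 is a doubly benzylic methine that cannot be corrected, so its absolute configuration is the one stereochemical fact the synthesis must actually set.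

The sensitive groups are two free guaiacyl phenols (easily oxidised, above all as phenoxides in air), the γ-hydroxy ester (lactonisation, epimerisation at C2) and the para-hydroxybenzylic C1–H. The two difficulties are the absolute control at C1 and telling apart the one-carbon substituents on C2 (ester level) and C3 (alcohol level), which sit on neighbouring, similarly substituted carbons.

The strategy rests on the following feature. Oxidation levels aside, ring A with C4, C3 and the hydroxymethyl carbon is one C6–C3 ferulic unit, and ring C with C1, C2 and the ester carbon is a second one. They are joined by C2–C3 (the carbons α to the two carboxyl carbons, the 8–8' bond) and by C1–C8a (the benzylic carbon of one unit to the ring carbon para to the methoxyl of the other).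

## Retrosynthetic reasoning

**17 back to 15 (no C–C bond cut).** The hydroxymethyl group on C3 is traced to a carboxylic acid, 16, which an acid-selective hydride donor can reduce beside the C2 methyl ester. Acid 16 comes from the all-trans dimethyl ester 15 by hydrolysis of one ester. The gain is that both side-chain carbons are now at the same oxidation level, which is how a dimerisation of two identical units delivers them. The forward hydrolysis must distinguish the C3 ester, flanked by one ring substituent, from the C2 ester, flanked by two.

**15 back to 13.** The two methoxyl groups are exchanged for two units of the auxiliary 6, and C3 is allowed the opposite configuration (bis(imide) 13, which passes through the cis diester 14). This is permissible because C2 and C3 of 15 are both α to esters and settle under basic alcoholysis into the all-trans arrangement dictated by C1. Only C1 then needs absolute control.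

**13 back to 12.** The C3=C4 double bond and two bromine atoms (on C8 and on ring C) are reintroduced. One hydrogenation removes all three features in the forward direction. The alkene is the trace that an oxidative dimerisation leaves behind, and the bromines are the blocking groups that such a dimerisation needs.

**12 back to two molecules of 9.** The bonds C2–C3 and C1–C8a are cut. This is the only pair of cuts that divides the skeleton into two identical molecules. The gain is two skeletal bonds, ring B and both stereocentres C1 and C2 in one step from one monomer. In the forward direction the two phenoxyl radicals must join through their α-carbons and not through a ring carbon, one methide must then be attacked by the ring of the other unit para to its methoxyl, and the auxiliary must bias the face of the α-carbon.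

**9 back to 1, 2 and 6.** The N–acyl bond of 9 is cut to give the auxiliary 6 and the cinnamic acid 4, which is handled as its phenol acetate 5 and coupled through 8. Acid 4 is cut at its Cα=Cβ bond into the aldehyde 1 and the two-carbon donor 2. These are reliable condensations, so that the risk of the route is concentrated in the dimerisation.

## Alternatives that were turned down

**Alternative 1:** Only C2–C3 is cut, so ring B is closed last from an open-chain substrate A1 in which C1 is already a stereocentre. A1 is the tert-butyldimethylsilyl ketene acetal of a 3,3-diarylpropanoate whose ring-A aryl group carries an ortho 3-methoxyallyl chain, with both phenols masked as pivalates.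
- *Forward key step:* A1 is oxidised at an anode in an alcohol solvent. The ketene acetal, the most easily oxidised π-system, gives a radical centre at C2 that adds 6-exo to C3 of the enol ether. The resulting centre at C10 is oxidised further and captured by the solvent, so the product A2 carries an ester on C2 and a dimethyl acetal on C3.
- *For it:* the two side-chain carbons leave the key step at different oxidation levels, which removes the regioselective ester hydrolysis on which the chosen route depends. C1 can be installed beforehand by a catalytic asymmetric conjugate arylation, a better precedented source of absolute configuration than an auxiliary in a radical coupling. On both points this alternative is the stronger one.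
- *Against it:* A1 is a moisture-sensitive compound at the end of a linear sequence of roughly ten steps. The two electron-rich arenes and the doubly benzylic C1–H are further anodic substrates even with acylated phenols. C2 and C3 arise under kinetic control in a radical cyclisation, and C3 becomes correctable only after the acetal has been hydrolysed. Two pivalates must finally be removed from a base-sensitive hydroxy ester.
- *Comparison:* the chosen strategy offers the whole carbon skeleton in one step from a monomer four steps from commercial material, and reaches the final stereochemical pattern by equilibration instead of kinetic control.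

**Alternative 2:** Ring B is opened by a Diels–Alder retron across C1–C2 and C3–C4. The diene is the (E)-aryl ortho-quinodimethane A4, released from the racemic benzylic sulfone A3, and the dienophile is the (5S)-menthyloxy butenolide A5.
- *Forward key step:* on heating, A3 undergoes cheletropic extrusion and A4 is intercepted by A5 in an endo transition state on the face anti to the menthyloxy group. The aryl-bearing diene terminus bonds to the carbon α to the lactone carbonyl, so the all-cis adduct A6 has the carbonyl on C2 and the acetal carbon on C3.
- *For it:* two bonds and three stereocentres are formed at once with a dienophile whose facial bias is well established, and C2 and C3 are again born at different oxidation levels. In absolute stereocontrol and in the C2/C3 differentiation this alternative is stronger than the chosen one.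
- *Against it:* A6 is all-cis while the target is all-trans, so C2 must be inverted relative to C1. That is possible only after the lactone and the acetal have been opened, through an equilibration of a ring-opened system that can re-close. A3 needs a multi-step synthesis, the extrusion needs high temperature, two benzyl ethers must be removed at the end, and the menthyl unit of the required sense derives from the less accessible enantiomer of the terpene alcohol.
- *Comparison:* the chosen strategy is shorter, has no thermolysis, needs no phenol protection after the monomer stage, and its kinetic product already has the 1,2-trans relationship of the target.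

**Alternative 3:** Only C1–C2 is cut. The substrate is the para-hydroxy diarylcarbinol A7, whose ring A carries a side chain with the C3 stereocentre already set (silyloxymethyl group) and a terminal malonate.
- *Forward key step:* mild acid or base converts A7 into the quinone methide A8, and the malonate carbon adds 1,6 to C1 in a 6-exo-trig closure. This gives A9 with the aryl group cis to the C3 substituent, both equatorial in a chair-like transition state.
- *For it:* the C2/C3 differentiation is inherent, C1 is controlled by a preset centre through a reversible conjugate addition, and the conditions are mild. In regiochemical certainty, and probably in relative configuration, this is the safest of the four strategies.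
- *Against it:* the C3 centre needs its own asymmetric sequence, and three orthogonal protecting groups must be managed. The geminal diester must afterwards lose one ester group at high temperature (Krapcho-type dealkoxycarbonylation), where the retro-1,6-addition is open and the configuration at C2 is set with uncertain selectivity. Two deprotections follow, for a total well above ten steps.
- *Comparison:* the chosen strategy is roughly half as long, convergent by symmetry, and carries free phenols from the monomer onwards.

Key step: step 5

Remark on the chemistry (assumption): the coupling in step 5 is taken to proceed through the non-chelated, dipole-opposed s-cis conformer of the imide in aqueous acetone; the auxiliary enantiomer is chosen to deliver (1R,2S)-12.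

## Route

Step 1
Reactants: 1 5-bromovanillin (3-bromo-4-hydroxy-5-methoxybenzaldehyde); 2 malonic acid
Product: 4 (E)-3-(3-bromo-4-hydroxy-5-methoxyphenyl)prop-2-enoic acid (5-bromoferulic acid), via arylidenemalonic acid 3 (not isolated)
Conditions: pyridine, piperidine (0.1 equiv), 90 °C; then cold aq. HCl
Reagents that add atoms: none
Why: Knoevenagel–Doebner condensation; the arylidenemalonic acid 3 loses CO2 in hot pyridine and gives the (E)-cinnamic acid, and the free phenol is tolerated as in the classical preparation of ferulic acid.

Step 2
Reactants: 4 (E)-3-(3-bromo-4-hydroxy-5-methoxyphenyl)prop-2-enoic acid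
Product: 5 (E)-3-(4-acetoxy-3-bromo-5-methoxyphenyl)prop-2-enoic acid
Conditions: Ac2O (1.5 equiv), 2 M aq. NaOH, 0 °C; then HCl to pH 2
Reagents that add atoms: acetic anhydride, CC(=O)OC(C)=O
Why: Schotten–Baumann O-acetylation of the phenoxide; the carboxylate is not acylated lastingly in water, and the acetate masks the acidic phenol for the acylation of step 3.

Step 3
Reactants: 5 (E)-3-(4-acetoxy-3-bromo-5-methoxyphenyl)prop-2-enoic acid; 6 4-benzyloxazolidin-2-one of the appropriate hand for (1R,2S)-12
Product: 8 3-[(E)-3-(4-acetoxy-3-bromo-5-methoxyphenyl)prop-2-enoyl]-4-benzyloxazolidin-2-one, via mixed pivalic anhydride 7 (not isolated)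
Conditions: PivCl, Et3N, THF, −20 °C; then LiCl, 6, −20 °C → rt
Reagents that add atoms: none
Why: N-acylation of an oxazolidinone by the mixed-anhydride method; the tert-butyl group steers attack to the cinnamoyl carbonyl of 7, and the LiCl/Et3N activation needs no strong base, so the aryl acetate, the (E)-alkene and the stereocentre of 6 are untouched.

Step 4
Reactants: 8 3-[(E)-3-(4-acetoxy-3-bromo-5-methoxyphenyl)prop-2-enoyl]-4-benzyloxazolidin-2-one
Product: 9 4-benzyl-3-[(E)-3-(3-bromo-4-hydroxy-5-methoxyphenyl)prop-2-enoyl]oxazolidin-2-one
Conditions: pyrrolidine (2.2 equiv), CH2Cl2, 0 °C; then 1 M HCl wash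
Reagents that add atoms: none
Why: Chemoselective aminolysis of an aryl acetate; the acetate of this acidic ortho-bromophenol is an activated ester that is cleaved far faster than the imide is attacked or the electron-rich cinnamoyl unit undergoes conjugate addition.

Step 5
Reactants: 9 4-benzyl-3-[(E)-3-(3-bromo-4-hydroxy-5-methoxyphenyl)prop-2-enoyl]oxazolidin-2-one (two molecules)
Product: 12 3,3'-{[(1R,2S)-8-bromo-1-(3-bromo-4-hydroxy-5-methoxyphenyl)-7-hydroxy-6-methoxy-1,2-dihydronaphthalene-2,3-diyl]dicarbonyl}bis(4-benzyloxazolidin-2-one), via bis(quinone methide) 10 (not isolated), via quinone methide phenol 11 (not isolated)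
Conditions: FeCl3·6H2O (2.2 equiv), acetone/H2O 4:1, 0 °C → rt, Ar
Reagents that add atoms: none
Why: FeCl3 (trivalent iron) takes one electron from each phenol of 9 and gives phenoxyl radicals whose spin reaches the carbon α to the imide carbonyl; radical–radical coupling there forms C2–C3 and gives the bis(quinone methide) 10. One methide of 10 tautomerises by loss of the proton on C3 to the phenolic (E)-cinnamoyl unit of 11, whose ring carbon para to the methoxyl adds to the remaining methide carbon in a 6-exo-trig Friedel–Crafts-type closure that forms C1–C8a and ring B, and proton loss from the arenium ion gives 12. The closest known reaction type is the FeCl3-mediated oxidative 8–8' dimerisation of sinapates and of ferulates blocked at C5 to trans-1-aryl-1,2-dihydronaphthalene-2,3-dicarboxylates. C2 is set in the coupling: in the dipole-opposed s-cis conformer of the imide the benzyl group of the auxiliary covers one face of the α-carbon, bonding on the open face gives 2S with the appropriate auxiliary enantiomer, and because C3 becomes trigonal this is the only centre of 10 that survives. C1 is set in the ring closure relative to C2: the aryl group enters trans to the C2 acyl group, both pseudoaxial, which avoids the peri contact with the bromine on C8 and the allylic strain with the C3 acyl group, hence 1R. The step needs 8–8' and not 8–5' coupling, which the bromine secures by occupying the ring position ortho to the phenol, and it needs closure para and not ortho to the methoxyl, which the stronger para activation and the crowding of the position between methoxyl and side chain favour. Aqueous acetone keeps the trivalent iron from chelating the imide, and the intramolecular closure is expected to outrun addition of water to the methide.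

Step 6
Reactants: 12 3,3'-{[(1R,2S)-8-bromo-1-(3-bromo-4-hydroxy-5-methoxyphenyl)-7-hydroxy-6-methoxy-1,2-dihydronaphthalene-2,3-diyl]dicarbonyl}bis(4-benzyloxazolidin-2-one)
Product: 13 3,3'-{[(1R,2S,3R)-7-hydroxy-1-(4-hydroxy-3-methoxyphenyl)-6-methoxy-1,2,3,4-tetrahydronaphthalene-2,3-diyl]dicarbonyl}bis(4-benzyloxazolidin-2-one)
Conditions: H2 (3 atm), 10% Pd/C, Et3N (3 equiv), EtOAc/EtOH 1:1, rt
Reagents that add atoms: none
Why: Heterogeneous catalytic hydrogenation saturates the styrene-type C3=C4 bond and hydrogenolyses both aryl C–Br bonds, with Et3N taking up the HBr; C1 and C2 are not touched and the benzyl groups of the auxiliaries are carbon-bound and inert. Hydrogen should arrive mainly on the face opposite the pseudoaxial C2 acyl group, which gives the 2,3-cis isomer (3R), but either C3 epimer converges in step 7.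

Step 7
Reactants: 13 3,3'-{[(1R,2S,3R)-7-hydroxy-1-(4-hydroxy-3-methoxyphenyl)-6-methoxy-1,2,3,4-tetrahydronaphthalene-2,3-diyl]dicarbonyl}bis(4-benzyloxazolidin-2-one)
Product: 15 dimethyl (1R,2S,3S)-7-hydroxy-1-(4-hydroxy-3-methoxyphenyl)-6-methoxy-1,2,3,4-tetrahydronaphthalene-2,3-dicarboxylate, via 2,3-cis dimethyl ester 14 (not isolated)
Conditions: NaOMe (6 equiv), MeOH, 0 °C → 50 °C, Ar; then 1 M HCl to pH 4
Reagents that add atoms: sodium methoxide, C[O-].[Na+]; methanol, CO
Why: Alkoxide transesterification of the N-acyl oxazolidinones at the exocyclic carbonyl releases both auxiliaries and gives 14, and the same base then epimerises the centres α to the esters. C1 is not acidic and keeps 1R, so the equilibrium settles on the all-equatorial isomer with 2S and 3S.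

Step 8
Reactants: 15 dimethyl (1R,2S,3S)-7-hydroxy-1-(4-hydroxy-3-methoxyphenyl)-6-methoxy-1,2,3,4-tetrahydronaphthalene-2,3-dicarboxylate
Product: 16 (1R,2S,3S)-7-hydroxy-1-(4-hydroxy-3-methoxyphenyl)-6-methoxy-2-(methoxycarbonyl)-1,2,3,4-tetrahydronaphthalene-3-carboxylic acid
Conditions: LiOH·H2O (4 equiv), THF/H2O 3:1, 0 °C → rt, Ar; then 1 M HCl
Reagents that add atoms: lithium hydroxide, [Li+].[OH-]; water, O
Why: Sterically governed mono-saponification; the C3 ester has one flanking ring substituent and the C2 ester has two (the C1 aryl group and C3), and the carboxylate formed first retards attack on its neighbour. Both centres are already in their thermodynamic configuration, so the base cannot erode them.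

Step 9
Reactants: 16 (1R,2S,3S)-7-hydroxy-1-(4-hydroxy-3-methoxyphenyl)-6-methoxy-2-(methoxycarbonyl)-1,2,3,4-tetrahydronaphthalene-3-carboxylic acid
Product: 17 methyl (1R,2S,3S)-7-hydroxy-1-(4-hydroxy-3-methoxyphenyl)-3-(hydroxymethyl)-6-methoxy-1,2,3,4-tetrahydronaphthalene-2-carboxylate
Conditions: BH3·SMe2 (5 equiv), THF, 0 °C → rt; then MeOH, 0 °C, neutral work-up
Reagents that add atoms: none
Why: Chemoselective borane reduction of a carboxylic acid beside an ester, through the acyloxyborane; the phenols are borylated only transiently and are released by the methanol quench. No stereocentre is involved, and the neutral work-up avoids lactonisation of the γ-hydroxy ester.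

## Compound list

1 | 5-bromovanillin (3-bromo-4-hydroxy-5-methoxybenzaldehyde) | O=Cc1cc(Br)c(O)c(OC)c1 | starting material
2 | malonic acid | OC(=O)CC(=O)O | starting material
3 | 2-[(3-bromo-4-hydroxy-5-methoxyphenyl)methylidene]propanedioic acid | OC(=O)C(=Cc1cc(Br)c(O)c(OC)c1)C(=O)O | intermediate (not isolated)
4 | (E)-3-(3-bromo-4-hydroxy-5-methoxyphenyl)prop-2-enoic acid | OC(=O)/C=C/c1cc(Br)c(O)c(OC)c1 | intermediate
5 | (E)-3-(4-acetoxy-3-bromo-5-methoxyphenyl)prop-2-enoic acid | CC(=O)Oc1c(Br)cc(/C=C/C(=O)O)cc1OC | intermediate
6 | 4-benzyloxazolidin-2-one (one enantiomer; free or attached, it is written and drawn without its configuration throughout) | O=C1NC(Cc2ccccc2)CO1 | starting material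
7 | (E)-3-(4-acetoxy-3-bromo-5-methoxyphenyl)prop-2-enoic 2,2-dimethylpropanoic anhydride | CC(=O)Oc1c(Br)cc(/C=C/C(=O)OC(=O)C(C)(C)C)cc1OC | intermediate (not isolated)
8 | 3-[(E)-3-(4-acetoxy-3-bromo-5-methoxyphenyl)prop-2-enoyl]-4-benzyloxazolidin-2-one | CC(=O)Oc1c(Br)cc(/C=C/C(=O)N2C(=O)OCC2Cc2ccccc2)cc1OC | intermediate
9 | 4-benzyl-3-[(E)-3-(3-bromo-4-hydroxy-5-methoxyphenyl)prop-2-enoyl]oxazolidin-2-one | O=C1OCC(Cc2ccccc2)N1C(=O)/C=C/c1cc(Br)c(O)c(OC)c1 | intermediate
10 | 3,3'-{(2S,3S)-2,3-bis[(3-bromo-5-methoxy-4-oxocyclohexa-2,5-dien-1-ylidene)methyl]butanedioyl}bis(4-benzyloxazolidin-2-one), methide geometry not fixed | O=C1OCC(Cc2ccccc2)N1C(=O)[C@@H](C=C1C=C(Br)C(=O)C(OC)=C1)[C@H](C=C1C=C(Br)C(=O)C(OC)=C1)C(=O)N1C(=O)OCC1Cc1ccccc1 | intermediate (not isolated)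
11 | 3,3'-{(2E,3S)-2-[(3-bromo-4-hydroxy-5-methoxyphenyl)methylidene]-3-[(3-bromo-5-methoxy-4-oxocyclohexa-2,5-dien-1-ylidene)methyl]butanedioyl}bis(4-benzyloxazolidin-2-one), methide geometry not fixed | O=C1OCC(Cc2ccccc2)N1C(=O)[C@@H](C=C1C=C(Br)C(=O)C(OC)=C1)/C(=C\c1cc(Br)c(O)c(OC)c1)C(=O)N1C(=O)OCC1Cc1ccccc1 | intermediate (not isolated)
12 | 3,3'-{[(1R,2S)-8-bromo-1-(3-bromo-4-hydroxy-5-methoxyphenyl)-7-hydroxy-6-methoxy-1,2-dihydronaphthalene-2,3-diyl]dicarbonyl}bis(4-benzyloxazolidin-2-one) | O=C(N1C(=O)OCC1Cc1ccccc1)C1=Cc2cc(OC)c(O)c(Br)c2[C@@H](c2cc(Br)c(O)c(OC)c2)[C@@H]1C(=O)N1C(=O)OCC1Cc1ccccc1 | intermediate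
13 | 3,3'-{[(1R,2S,3R)-7-hydroxy-1-(4-hydroxy-3-methoxyphenyl)-6-methoxy-1,2,3,4-tetrahydronaphthalene-2,3-diyl]dicarbonyl}bis(4-benzyloxazolidin-2-one) | O=C(N1C(=O)OCC1Cc1ccccc1)[C@@H]1[C@H](C(=O)N2C(=O)OCC2Cc2ccccc2)Cc2cc(OC)c(O)cc2[C@H]1c1ccc(O)c(OC)c1 | intermediate
14 | dimethyl (1R,2S,3R)-7-hydroxy-1-(4-hydroxy-3-methoxyphenyl)-6-methoxy-1,2,3,4-tetrahydronaphthalene-2,3-dicarboxylate | COC(=O)[C@@H]1[C@H](C(=O)OC)Cc2cc(OC)c(O)cc2[C@H]1c1ccc(O)c(OC)c1 | intermediate (not isolated)
15 | dimethyl (1R,2S,3S)-7-hydroxy-1-(4-hydroxy-3-methoxyphenyl)-6-methoxy-1,2,3,4-tetrahydronaphthalene-2,3-dicarboxylate | COC(=O)[C@@H]1[C@@H](C(=O)OC)Cc2cc(OC)c(O)cc2[C@H]1c1ccc(O)c(OC)c1 | intermediate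
16 | (1R,2S,3S)-7-hydroxy-1-(4-hydroxy-3-methoxyphenyl)-6-methoxy-2-(methoxycarbonyl)-1,2,3,4-tetrahydronaphthalene-3-carboxylic acid | COC(=O)[C@@H]1[C@@H](C(=O)O)Cc2cc(OC)c(O)cc2[C@H]1c1ccc(O)c(OC)c1 | intermediate
17 | methyl (1R,2S,3S)-7-hydroxy-1-(4-hydroxy-3-methoxyphenyl)-3-(hydroxymethyl)-6-methoxy-1,2,3,4-tetrahydronaphthalene-2-carboxylate | COC(=O)[C@@H]1[C@@H](CO)Cc2cc(OC)c(O)cc2[C@H]1c1ccc(O)c(OC)c1 | target

## Step count and least certain steps

Total: 9 steps. Longest linear sequence: 9 steps (1 to 17); the auxiliary 6 enters at step 3.

**Step 5 (key step).** Several things can go wrong: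
- Weak facial discrimination in the radical coupling, because the benzyl group lies far from the α-carbon in the non-chelated conformer; heterochiral coupling would feed both C1/C2 series.
- Addition of water to the methide, or tautomerisation of both methides without ring closure.
- Ring closure ortho instead of para to the methoxyl.
- Further dehydrogenation to the naphthalene level.

Modest selectivity is tolerable, because the auxiliaries are still attached and the stereoisomers of 12 are therefore diastereomers that can be separated.

Fallback, which gives up auxiliary control: the sequence sets out from 4. Fischer esterification (MeOH, cat. H2SO4, reflux) gives methyl (E)-3-(3-bromo-4-hydroxy-5-methoxyphenyl)prop-2-enoate F1. The same FeCl3 oxidation, now without any stereochemical demand, should give the racemic trans diester, that is dimethyl (1R,2S)-8-bromo-1-(3-bromo-4-hydroxy-5-methoxyphenyl)-7-hydroxy-6-methoxy-1,2-dihydronaphthalene-2,3-dicarboxylate F2 together with the (1S,2R) enantiomer F3. These are parted by preparative chromatography on a chiral stationary phase. Hydrogenation of F2 under the conditions of step 6 leads to 14, where the route is rejoined, and the methoxide treatment of step 7 carries 14 on to 15.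

**Step 8.** Discrimination between the two esters may be insufficient (attack at the C2 ester, or hydrolysis of both), since it rests on a single additional flanking substituent. Fallback: from 15, direct reduction with LiEt3BH (THF, −78 → −20 °C, excess to allow for the two phenols). The bulky hydride should differentiate the two esters more sharply than hydroxide, and it converts the C3 ester straight into the hydroxymethyl group, so the route is rejoined at 17 one step earlier. No new compound lies on this path.

**Step 7.** Methoxide may attack the ring carbonyl of the oxazolidinone on the hindered C2 acyl group (ring opening instead of acyl transfer), or epimerisation may stop short of equilibrium. Fallback: from 13, hydrolysis with LiOH/H2O2 (THF/H2O, 0 °C), which is selective for the exocyclic carbonyl even in hindered imides, should give (1R,2S,3R)-7-hydroxy-1-(4-hydroxy-3-methoxyphenyl)-6-methoxy-1,2,3,4-tetrahydronaphthalene-2,3-dicarboxylic acid F4. Esterification (SOCl2, MeOH, 0 °C → reflux) returns to 14, where the route is rejoined, and NaOMe is then needed only as the equilibrating base on the way to 15.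

**Step 6.** Saturation of the hindered trisubstituted alkene beside the bulky imide may stall after the fast loss of bromine, or the ring may be dehydrogenated on palladium. Fallback: from 12, the two reductions are separated.
- Homogeneous hydrogenation with [Ir(cod)(PCy3)(py)]PF6 (H2 1 atm, CH2Cl2, rt) leaves the aryl bromides alone. It delivers hydrogen to the face on which the C2 imide carbonyl binds the metal, and should give 3,3'-{[(1R,2S,3S)-8-bromo-1-(3-bromo-4-hydroxy-5-methoxyphenyl)-7-hydroxy-6-methoxy-1,2,3,4-tetrahydronaphthalene-2,3-diyl]dicarbonyl}bis(4-benzyloxazolidin-2-one) F5.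
- Hydrodebromination (H2, Pd/C, Et3N), now without an alkene to reduce, gives 3,3'-{[(1R,2S,3S)-7-hydroxy-1-(4-hydroxy-3-methoxyphenyl)-6-methoxy-1,2,3,4-tetrahydronaphthalene-2,3-diyl]dicarbonyl}bis(4-benzyloxazolidin-2-one) F6.
- The methoxide treatment of step 7 converts F6 into 15, where the route is rejoined.

## Further compounds

F1 | step 5 | methyl (E)-3-(3-bromo-4-hydroxy-5-methoxyphenyl)prop-2-enoate | COC(=O)/C=C/c1cc(Br)c(O)c(OC)c1
F2 | step 5 | dimethyl (1R,2S)-8-bromo-1-(3-bromo-4-hydroxy-5-methoxyphenyl)-7-hydroxy-6-methoxy-1,2-dihydronaphthalene-2,3-dicarboxylate | COC(=O)C1=Cc2cc(OC)c(O)c(Br)c2[C@@H](c2cc(Br)c(O)c(OC)c2)[C@@H]1C(=O)OC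
F3 | step 5 | dimethyl (1S,2R)-8-bromo-1-(3-bromo-4-hydroxy-5-methoxyphenyl)-7-hydroxy-6-methoxy-1,2-dihydronaphthalene-2,3-dicarboxylate | COC(=O)C1=Cc2cc(OC)c(O)c(Br)c2[C@H](c2cc(Br)c(O)c(OC)c2)[C@H]1C(=O)OC
F0 | step 8 | none | none
F4 | step 7 | (1R,2S,3R)-7-hydroxy-1-(4-hydroxy-3-methoxyphenyl)-6-methoxy-1,2,3,4-tetrahydronaphthalene-2,3-dicarboxylic acid | OC(=O)[C@@H]1[C@H](C(=O)O)Cc2cc(OC)c(O)cc2[C@H]1c1ccc(O)c(OC)c1
F5 | step 6 | 3,3'-{[(1R,2S,3S)-8-bromo-1-(3-bromo-4-hydroxy-5-methoxyphenyl)-7-hydroxy-6-methoxy-1,2,3,4-tetrahydronaphthalene-2,3-diyl]dicarbonyl}bis(4-benzyloxazolidin-2-one) | O=C(N1C(=O)OCC1Cc1ccccc1)[C@@H]1[C@@H](C(=O)N2C(=O)OCC2Cc2ccccc2)Cc2cc(OC)c(O)c(Br)c2[C@H]1c1cc(Br)c(O)c(OC)c1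
F6 | step 6 | 3,3'-{[(1R,2S,3S)-7-hydroxy-1-(4-hydroxy-3-methoxyphenyl)-6-methoxy-1,2,3,4-tetrahydronaphthalene-2,3-diyl]dicarbonyl}bis(4-benzyloxazolidin-2-one) | O=C(N1C(=O)OCC1Cc1ccccc1)[C@@H]1[C@@H](C(=O)N2C(=O)OCC2Cc2ccccc2)Cc2cc(OC)c(O)cc2[C@H]1c1ccc(O)c(OC)c1
A1 | alternative 1 | tert-butyldimethylsilyl methyl ketene acetal of the (R)-3,3-diarylpropanoate with an ortho 3-methoxyallyl chain on the ring-A aryl group, both phenols as pivalates, alkene geometries not fixed | COC(O[Si](C)(C)C(C)(C)C)=C[C@H](c1ccc(OC(=O)C(C)(C)C)c(OC)c1)c1cc(OC(=O)C(C)(C)C)c(OC)cc1CC=COC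
A2 | alternative 1 | methyl (1R,2S,3S)-3-(dimethoxymethyl)-6-methoxy-1-[3-methoxy-4-(pivaloyloxy)phenyl]-7-(pivaloyloxy)-1,2,3,4-tetrahydronaphthalene-2-carboxylate | COC(=O)[C@@H]1[C@@H](C(OC)OC)Cc2cc(OC)c(OC(=O)C(C)(C)C)cc2[C@H]1c1ccc(OC(=O)C(C)(C)C)c(OC)c1
A3 | alternative 2 | 6-(benzyloxy)-1-[4-(benzyloxy)-3-methoxyphenyl]-5-methoxy-1,3-dihydro-2-benzothiophene 2,2-dioxide, racemic (its stereocentre is lost in the key step) | O=S1(=O)Cc2cc(OC)c(OCc3ccccc3)cc2C1c1ccc(OCc2ccccc2)c(OC)c1
A4 | alternative 2 | (E)-aryl ortho-quinodimethane: 5-(benzyloxy)-6-{(E)-[4-(benzyloxy)-3-methoxyphenyl]methylidene}-4-methoxy-1-methylidenecyclohexa-2,4-diene skeleton, aryl group on the outer side | C=C1C=C(OC)C(OCc2ccccc2)=C\C1=C/c1ccc(OCc2ccccc2)c(OC)c1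
A5 | alternative 2 | (5S)-5-{[(1S,2R,5S)-5-methyl-2-(propan-2-yl)cyclohexyl]oxy}furan-2(5H)-one | CC(C)[C@H]1CC[C@H](C)C[C@@H]1O[C@H]1OC(=O)C=C1
A6 | alternative 2 | all-cis cycloadduct: 1-aryl tetralin cis-fused across C2–C3 to a menthyloxy butyrolactone (carbonyl on C2, acetal carbon on C3), both phenols as benzyl ethers | CC(C)[C@H]1CC[C@H](C)C[C@@H]1O[C@H]1OC(=O)[C@@H]2[C@H](c3ccc(OCc4ccccc4)c(OC)c3)c3cc(OCc4ccccc4)c(OC)cc3C[C@H]12
A7 | alternative 3 | dimethyl 2-[(2S)-1-{4-(benzyloxy)-2-[hydroxy(4-hydroxy-3-methoxyphenyl)methyl]-5-methoxyphenyl}-3-[(tert-butyldimethylsilyl)oxy]propan-2-yl]propanedioate, carbinol centre not fixed | COC(=O)C(C(=O)OC)[C@@H](CO[Si](C)(C)C(C)(C)C)Cc1cc(OC)c(OCc2ccccc2)cc1C(O)c1ccc(O)c(OC)c1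
A8 | alternative 3 | quinone methide derived from A7 by loss of the carbinol hydroxyl, methide geometry not fixed | COC(=O)C(C(=O)OC)[C@@H](CO[Si](C)(C)C(C)(C)C)Cc1cc(OC)c(OCc2ccccc2)cc1C=C1C=CC(=O)C(OC)=C1
A9 | alternative 3 | dimethyl (1R,3S)-7-(benzyloxy)-3-{[(tert-butyldimethylsilyl)oxy]methyl}-1-(4-hydroxy-3-methoxyphenyl)-6-methoxy-3,4-dihydronaphthalene-2,2(1H)-dicarboxylate | COC(=O)C1(C(=O)OC)[C@@H](CO[Si](C)(C)C(C)(C)C)Cc2cc(OC)c(OCc3ccccc3)cc2[C@H]1c1ccc(O)c(OC)c1
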